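**Retrosynthetic overview**

1. The target comes from a diacid with both phenols benzylated, and that from a diaryl ether in which the two carboxyl carbons (C1 of ring A, C1' of ring B) are silyloxymethyl groups. Both are oxidized together after ring construction, and BCl3 then frees the two phenols.
2. Feature used: ring B (C1' CO2H, C2' O–aryl, C3' H, C4' CH3, C5' H, C6' OH) has the C6' hydroxyl and the C2' ether oxygen meta to each other, with the carboxyl carbon C1' between them and the methyl para to C1'. A cyclobutenone and an oxygen-substituted alkyne give exactly this pattern.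
3. Key disconnection: C1'–C6' and C2'–C3' of ring B lead back to 3-methylcyclobutenone and the ring A aryl 3-(silyloxy)prop-1-ynyl ether. The diaryl ether oxygen is thus attached to an sp carbon by vinylic substitution, and no aryl–oxygen coupling is needed.
4. The alkynyl ether comes from the (E)-1,2-dichlorovinyl ether of a ring A salicylaldehyde (C1 CHO, C2 OH, C3 OBn, C4 Cl, C5 OMe). That aldehyde is made from 2-chloro-3-methoxyphenol by ortho-formylation, benzylation, Baeyer–Villiger oxidation and a second ortho-formylation. The cyclobutenone comes from propyne and dichloroketene.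
5. Ring order: ring A is bought as a benzene ring and only decorated; ring B is the single ring formed, in the benzannulation.

Key step: step 12

Assumption: 2-chloro-3-methoxyphenol is taken as a catalogue compound; otherwise monomethylation of 2-chlororesorcinol would supply it.
Abbreviations: Bn = benzyl; TBS = tert-butyldimethylsilyl; ArO = 2-(benzyloxy)-6-{[(tert-butyldimethylsilyl)oxy]methyl}-3-chloro-4-methoxyphenoxy (ring A, bonded through the oxygen at its C2).

**Route**

Step 1
Reactants: 1 2-chloro-3-methoxyphenol
Product: 3 3-chloro-2-hydroxy-4-methoxybenzaldehyde, via salicyl alcohol 2 (not isolated)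
Conditions: MgCl2, Et3N, (CH2O)n, MeCN, reflux; aq HCl
Reagents that add atoms: formaldehyde (from paraformaldehyde), C=O
Why: Magnesium-mediated ortho-formylation (Casnati–Skattebøl) through the chelate ArOMgCl delivers formaldehyde only to the one free position ortho to the hydroxyl (the other carries chlorine), and a second formaldehyde oxidizes the hydroxymethyl intermediate 2 by hydride transfer.

Step 2
Reactants: 3 3-chloro-2-hydroxy-4-methoxybenzaldehyde
Product: 4 2-(benzyloxy)-3-chloro-4-methoxybenzaldehyde
Conditions: BnBr, K2CO3, DMF, 60 °C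
Reagents that add atoms: benzyl bromide, BrCc1ccccc1
Why: Williamson etherification of the phenoxide protects the oxygen that becomes the ring A C3 hydroxyl as a benzyl ether, which BCl3 can later remove without touching the aryl chloride.

Step 3
Reactants: 4 2-(benzyloxy)-3-chloro-4-methoxybenzaldehyde
Product: 6 2-(benzyloxy)-3-chloro-4-methoxyphenol, via aryl formate 5 (not isolated)
Conditions: mCPBA, CH2Cl2, rt; then K2CO3 (cat.), MeOH, rt
Reagents that add atoms: mCPBA, OOC(=O)c1cccc(Cl)c1
Why: In this Baeyer–Villiger (Dakin-type) oxidation the aryl group, carrying ortho and para oxygen donors, migrates in preference to hydride, and methanolysis of formate 5 frees the phenol that becomes the ether oxygen at ring A C2.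

Step 4
Reactants: 6 2-(benzyloxy)-3-chloro-4-methoxyphenol
Product: 8 3-(benzyloxy)-4-chloro-2-hydroxy-5-methoxybenzaldehyde, via salicyl alcohol 7 (not isolated)
Conditions: MgCl2, Et3N, (CH2O)n, MeCN, reflux; aq HCl
Reagents that add atoms: formaldehyde (from paraformaldehyde), C=O
Why: A second magnesium-mediated ortho-formylation can only attack the single free ortho position of 6, so the carbon that becomes the ring A carboxyl group enters para to chlorine with no regioisomer possible.

Step 5
Reactants: 8 3-(benzyloxy)-4-chloro-2-hydroxy-5-methoxybenzaldehyde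
Product: 9 3-(benzyloxy)-4-chloro-2-{[(E)-1,2-dichloroethenyl]oxy}-5-methoxybenzaldehyde
Conditions: Cl2C=CHCl, K2CO3, DMF, 70 °C
Reagents that add atoms: trichloroethylene, ClC=C(Cl)Cl
Why: K2CO3 converts trichloroethylene into dichloroacetylene, to which the phenoxide of 8 adds anti to give the (E)-1,2-dichlorovinyl ether, a known vinylic substitution at phenol oxygen that a non-enolizable aldehyde tolerates.

Step 6
Reactants: 9 3-(benzyloxy)-4-chloro-2-{[(E)-1,2-dichloroethenyl]oxy}-5-methoxybenzaldehyde
Product: 10 [3-(benzyloxy)-4-chloro-2-{[(E)-1,2-dichloroethenyl]oxy}-5-methoxyphenyl]methanol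
Conditions: NaBH4, MeOH/THF, 0 °C
Reagents that add atoms: none
Why: Borohydride reduction of the aldehyde leaves the vinyl chlorides untouched and parks the ring A carboxyl carbon at the alcohol level, because an aldehyde or ester ortho to the vinyl ether would not survive n-BuLi in step 8.

Step 7
Reactants: 10 [3-(benzyloxy)-4-chloro-2-{[(E)-1,2-dichloroethenyl]oxy}-5-methoxyphenyl]methanol
Product: 11 tert-butyl{[3-(benzyloxy)-4-chloro-2-{[(E)-1,2-dichloroethenyl]oxy}-5-methoxyphenyl]methoxy}dimethylsilane
Conditions: TBSCl, imidazole, DMF, rt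
Reagents that add atoms: tert-butyldimethylsilyl chloride, CC(C)(C)[Si](C)(C)Cl
Why: Standard silylation of a primary benzylic alcohol removes the acidic proton and gives a group that is inert to organolithium reagents.

Step 8
Reactants: 11 tert-butyl{[3-(benzyloxy)-4-chloro-2-{[(E)-1,2-dichloroethenyl]oxy}-5-methoxyphenyl]methoxy}dimethylsilane
Product: 14 3-(ArO)prop-2-yn-1-ol, via chloroalkynyl ether 12 (not isolated), via lithium alkynyl ether 13 (not isolated)
Conditions: n-BuLi (2.5 equiv), THF, −78 °C; then (CH2O)n, −78 °C → rt; aq NH4Cl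
Reagents that add atoms: formaldehyde (from paraformaldehyde), C=O
Why: n-BuLi removes the vinylic hydrogen with loss of LiCl to give chloroalkyne 12, chlorine–lithium exchange with a second equivalent gives the acetylide ArOC≡CLi 13, and 13 adds to formaldehyde, which is the established dichlorovinyl ether route to substituted aryl alkynyl ethers and leaves silyl ether, benzyl ether and aryl chloride intact at −78 °C.

Step 9
Reactants: 14 3-(ArO)prop-2-yn-1-ol
Product: 15 tert-butyl{[3-(ArO)prop-2-yn-1-yl]oxy}dimethylsilane
Conditions: TBSCl, imidazole (excess), CH2Cl2, 0 °C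
Reagents that add atoms: tert-butyldimethylsilyl chloride, CC(C)(C)[Si](C)(C)Cl
Why: Silylation of the primary propargylic alcohol under buffered, non-acidic conditions should spare the acid-sensitive alkynyl ether and gives both carboxyl carbons the same protecting group.

Step 10
Reactants: 16 propyne
Product: 17 4,4-dichloro-3-methylcyclobut-2-en-1-one
Conditions: Cl3CCOCl, Zn(Cu) couple, Et2O/DME, rt
Reagents that add atoms: trichloroacetyl chloride (delivers dichloroketene), ClC(=O)C(Cl)(Cl)Cl
Why: Dichloroketene generated by zinc dechlorination adds [2+2] to the terminal alkyne with its carbonyl carbon bonding to the unsubstituted alkyne carbon, which places the methyl group at C3.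

Step 11
Reactants: 17 4,4-dichloro-3-methylcyclobut-2-en-1-one
Product: 18 3-methylcyclobut-2-en-1-one
Conditions: Zn, AcOH, TMEDA, EtOH, 0 °C → rt
Reagents that add atoms: none
Why: Buffered zinc reduction removes both α-chlorines of the dichloroketone, as established for 3-alkylcyclobutenones, and the volatile product would be carried on as a solution.

Step 12
Reactants: 15 tert-butyl{[3-(ArO)prop-2-yn-1-yl]oxy}dimethylsilane; 18 3-methylcyclobut-2-en-1-one
Product: 23 3-(ArO)-2-{[(tert-butyldimethylsilyl)oxy]methyl}-5-methylphenol, via vinylketene 19 (not isolated), via vinylcyclobutenone 20 (not isolated), via dienylketene 21 (not isolated), via cyclohexadienone 22 (not isolated)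
Conditions: 18 (2 equiv), toluene, 80 °C then 110 °C, sealed tube
Reagents that add atoms: none
Why: Heating opens 18 by four-electron electrocyclic ring opening to vinylketene 19, which adds [2+2] to the electron-rich triple bond of 15 so that the ketene carbonyl carbon (future C6') bonds to the alkyne carbon carrying the silyloxymethyl group (C1') and the ketene α-carbon (future C3') bonds to the oxygen-bearing alkyne carbon (C2'), giving vinylcyclobutenone 20. Reversible four-electron opening of 20 gives dienylketene 21, whose thermal disrotatory six-electron electrocyclization (new C5'–C6' bond) closes ring B as cyclohexadienone 22, and tautomerization gives phenol 23. The closest known reaction is the Danheiser benzannulation of cyclobutenones with alkoxy- and siloxyalkynes, of which an aryl alkynyl ether is a less electron-rich member. No stereocenter is formed in 23, the single transient one in 20 being destroyed on ring opening. The selectivity needed is the regiochemistry of the [2+2] step, secured by donation from the ether oxygen, which makes the alkyne carbon remote from oxygen the nucleophilic terminus that attacks the ketene carbonyl carbon, so that the silyloxymethyl carbon ends between OH and O–aryl and the methyl from C3 of 18 lands at C4'. Because the aryl group offers no β-hydrogen, the retro-ene loss of alkene that limits alkyl alkynyl ethers at these temperatures cannot occur, and the ring A chloride, benzyl ether and silyl ethers are thermally inert.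

Step 13
Reactants: 23 3-(ArO)-2-{[(tert-butyldimethylsilyl)oxy]methyl}-5-methylphenol
Product: 24 1-(benzyloxy)-3-(ArO)-2-{[(tert-butyldimethylsilyl)oxy]methyl}-5-methylbenzene
Conditions: BnBr, K2CO3, DMF, rt
Reagents that add atoms: benzyl bromide, BrCc1ccccc1
Why: Williamson benzylation masks the new ring B phenol so that no free phenol is exposed to the oxidants of steps 15 and 16, and both benzyl groups can leave together at the end.

Step 14
Reactants: 24 1-(benzyloxy)-3-(ArO)-2-{[(tert-butyldimethylsilyl)oxy]methyl}-5-methylbenzene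
Product: 25 [3-(benzyloxy)-2-[3-(benzyloxy)-2-(hydroxymethyl)-5-methylphenoxy]-4-chloro-5-methoxyphenyl]methanol
Conditions: Bu4NF, THF, 0 °C → rt
Reagents that add atoms: none
Why: Fluoride cleaves both primary silyl ethers in one operation through the strong Si–F bond, while benzyl ethers, the aryl chloride and the diaryl ether are unaffected.

Step 15
Reactants: 25 [3-(benzyloxy)-2-[3-(benzyloxy)-2-(hydroxymethyl)-5-methylphenoxy]-4-chloro-5-methoxyphenyl]methanol
Product: 26 3-(benzyloxy)-2-[3-(benzyloxy)-2-formyl-5-methylphenoxy]-4-chloro-5-methoxybenzaldehyde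
Conditions: Dess–Martin periodinane, CH2Cl2, rt
Reagents that add atoms: none
Why: Dess–Martin oxidation converts both benzylic alcohols cleanly to aldehydes without over-oxidation, and with the phenols masked nothing else in 25 is oxidizable.

Step 16
Reactants: 26 3-(benzyloxy)-2-[3-(benzyloxy)-2-formyl-5-methylphenoxy]-4-chloro-5-methoxybenzaldehyde
Product: 27 3-(benzyloxy)-2-[3-(benzyloxy)-2-carboxy-5-methylphenoxy]-4-chloro-5-methoxybenzoic acid
Conditions: NaClO2, NaH2PO4, 2-methyl-2-butene, t-BuOH/H2O, rt
Reagents that add atoms: sodium chlorite, [Na+].[O-]Cl=O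
Why: Pinnick oxidation takes even di-ortho-substituted aryl aldehydes to the acids, and 2-methyl-2-butene scavenges the hypochlorous acid that could otherwise chlorinate the electron-rich rings.

Step 17
Reactants: 27 3-(benzyloxy)-2-[3-(benzyloxy)-2-carboxy-5-methylphenoxy]-4-chloro-5-methoxybenzoic acid
Product: 28 2-(2-carboxy-3-hydroxy-5-methylphenoxy)-4-chloro-3-hydroxy-5-methoxybenzoic acid (target)
Conditions: BCl3 (excess), C6HMe5, CH2Cl2, −78 → 0 °C; aq work-up
Reagents that add atoms: none
Why: Lewis-acid debenzylation with BCl3 and pentamethylbenzene as benzyl cation scavenger cleaves both aryl benzyl ethers at low temperature, while the C5 methyl ether (no neighbouring carbonyl to chelate), the aryl chloride and the diaryl ether should persist, a selectivity that hydrogenolysis would not offer for the chloride.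

**Compound list**

1 | 2-chloro-3-methoxyphenol | COc1cccc(O)c1Cl | starting material
2 | 2-chloro-6-(hydroxymethyl)-3-methoxyphenol | COc1ccc(CO)c(O)c1Cl | intermediate
3 | 3-chloro-2-hydroxy-4-methoxybenzaldehyde | COc1ccc(C=O)c(O)c1Cl | intermediate
4 | 2-(benzyloxy)-3-chloro-4-methoxybenzaldehyde | COc1ccc(C=O)c(OCc2ccccc2)c1Cl | intermediate
5 | 2-(benzyloxy)-3-chloro-4-methoxyphenyl formate | COc1ccc(OC=O)c(OCc2ccccc2)c1Cl | intermediate
6 | 2-(benzyloxy)-3-chloro-4-methoxyphenol | COc1ccc(O)c(OCc2ccccc2)c1Cl | intermediate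
7 | 2-(benzyloxy)-3-chloro-6-(hydroxymethyl)-4-methoxyphenol | COc1cc(CO)c(O)c(OCc2ccccc2)c1Cl | intermediate
8 | 3-(benzyloxy)-4-chloro-2-hydroxy-5-methoxybenzaldehyde | COc1cc(C=O)c(O)c(OCc2ccccc2)c1Cl | intermediate
9 | 3-(benzyloxy)-4-chloro-2-{[(E)-1,2-dichloroethenyl]oxy}-5-methoxybenzaldehyde | COc1cc(C=O)c(O/C(Cl)=C\Cl)c(OCc2ccccc2)c1Cl | intermediate
10 | [3-(benzyloxy)-4-chloro-2-{[(E)-1,2-dichloroethenyl]oxy}-5-methoxyphenyl]methanol | COc1cc(CO)c(O/C(Cl)=C\Cl)c(OCc2ccccc2)c1Cl | intermediate
11 | tert-butyl{[3-(benzyloxy)-4-chloro-2-{[(E)-1,2-dichloroethenyl]oxy}-5-methoxyphenyl]methoxy}dimethylsilane | COc1cc(CO[Si](C)(C)C(C)(C)C)c(O/C(Cl)=C\Cl)c(OCc2ccccc2)c1Cl | intermediate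
12 | tert-butyl{[3-(benzyloxy)-4-chloro-2-[(chloroethynyl)oxy]-5-methoxyphenyl]methoxy}dimethylsilane | COc1cc(CO[Si](C)(C)C(C)(C)C)c(OC#CCl)c(OCc2ccccc2)c1Cl | intermediate
13 | lithium 2-(ArO)ethynide, ArOC≡CLi | COc1cc(CO[Si](C)(C)C(C)(C)C)c(OC#C[Li])c(OCc2ccccc2)c1Cl | intermediate
14 | 3-[2-(benzyloxy)-6-{[(tert-butyldimethylsilyl)oxy]methyl}-3-chloro-4-methoxyphenoxy]prop-2-yn-1-ol | COc1cc(CO[Si](C)(C)C(C)(C)C)c(OC#CCO)c(OCc2ccccc2)c1Cl | intermediate
15 | tert-butyl({3-[2-(benzyloxy)-6-{[(tert-butyldimethylsilyl)oxy]methyl}-3-chloro-4-methoxyphenoxy]prop-2-yn-1-yl}oxy)dimethylsilane | COc1cc(CO[Si](C)(C)C(C)(C)C)c(OC#CCO[Si](C)(C)C(C)(C)C)c(OCc2ccccc2)c1Cl | intermediate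
16 | propyne | CC#C | starting material
17 | 4,4-dichloro-3-methylcyclobut-2-en-1-one | CC1=CC(=O)C1(Cl)Cl | intermediate
18 | 3-methylcyclobut-2-en-1-one | CC1=CC(=O)C1 | intermediate
19 | 3-methylbuta-1,3-dien-1-one (isopropenylketene) | CC(=C)C=C=O | intermediate
20 | 3-(ArO)-2-{[(tert-butyldimethylsilyl)oxy]methyl}-4-(prop-1-en-2-yl)cyclobut-2-en-1-one (racemic) | CC(=C)C1C(=O)C(CO[Si](C)(C)C(C)(C)C)=C1Oc1c(CO[Si](C)(C)C(C)(C)C)cc(OC)c(Cl)c1OCc1ccccc1 | intermediate
21 | 3-(ArO)-2-{[(tert-butyldimethylsilyl)oxy]methyl}-5-methylhexa-1,3,5-trien-1-one, ketene carbon and isopropenyl group cis on the C3=C4 bond | O=C=C(CO[Si](C)(C)C(C)(C)C)/C(Oc1c(CO[Si](C)(C)C(C)(C)C)cc(OC)c(Cl)c1OCc1ccccc1)=C\C(C)=C | intermediate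
22 | 3-(ArO)-2-{[(tert-butyldimethylsilyl)oxy]methyl}-5-methylcyclohexa-2,4-dien-1-one | CC1=CC(Oc2c(CO[Si](C)(C)C(C)(C)C)cc(OC)c(Cl)c2OCc2ccccc2)=C(CO[Si](C)(C)C(C)(C)C)C(=O)C1 | intermediate
23 | 3-[2-(benzyloxy)-6-{[(tert-butyldimethylsilyl)oxy]methyl}-3-chloro-4-methoxyphenoxy]-2-{[(tert-butyldimethylsilyl)oxy]methyl}-5-methylphenol | COc1cc(CO[Si](C)(C)C(C)(C)C)c(Oc2cc(C)cc(O)c2CO[Si](C)(C)C(C)(C)C)c(OCc2ccccc2)c1Cl | intermediate
24 | benzyl ether of 23 at the ring B phenol: 1-(benzyloxy)-3-(ArO)-2-{[(tert-butyldimethylsilyl)oxy]methyl}-5-methylbenzene | COc1cc(CO[Si](C)(C)C(C)(C)C)c(Oc2cc(C)cc(OCc3ccccc3)c2CO[Si](C)(C)C(C)(C)C)c(OCc2ccccc2)c1Cl | intermediate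
25 | [3-(benzyloxy)-2-[3-(benzyloxy)-2-(hydroxymethyl)-5-methylphenoxy]-4-chloro-5-methoxyphenyl]methanol | COc1cc(CO)c(Oc2cc(C)cc(OCc3ccccc3)c2CO)c(OCc2ccccc2)c1Cl | intermediate
26 | 3-(benzyloxy)-2-[3-(benzyloxy)-2-formyl-5-methylphenoxy]-4-chloro-5-methoxybenzaldehyde | COc1cc(C=O)c(Oc2cc(C)cc(OCc3ccccc3)c2C=O)c(OCc2ccccc2)c1Cl | intermediate
27 | 3-(benzyloxy)-2-[3-(benzyloxy)-2-carboxy-5-methylphenoxy]-4-chloro-5-methoxybenzoic acid | COc1cc(C(=O)O)c(Oc2cc(C)cc(OCc3ccccc3)c2C(=O)O)c(OCc2ccccc2)c1Cl | intermediate
28 | 2-(2-carboxy-3-hydroxy-5-methylphenoxy)-4-chloro-3-hydroxy-5-methoxybenzoic acid | COc1cc(C(=O)O)c(Oc2cc(C)cc(O)c2C(=O)O)c(O)c1Cl | target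

**Step count and risks**

Total step count: 17. Longest linear sequence: 15 steps (steps 1–9 and 12–17); the two-step cyclobutenone branch (steps 10–11) joins at step 12.

Steps most likely to fail:

1. Step 12. Capture of vinylketene 19 by the alkyne may be too slow, because the aryloxy group is a weaker donor than an alkoxy group and is flanked by two ortho substituents; the ketene would then dimerize or oligomerize. The product phenol may also be acylated by excess ketene, which a methanolic KOH work-up would reverse. Fallback, setting out from 8 and returning at 26: the diaryl ether is made by nucleophilic aromatic substitution instead. Purchased 2,6-difluoro-4-methylbenzaldehyde is treated with benzyl alcohol and KOtBu in THF at 0 °C to give 2-(benzyloxy)-6-fluoro-4-methylbenzaldehyde F1, the first substitution deactivating the ring toward a second. The phenoxide of 8 (K2CO3, DMF, 100 °C) then displaces the remaining fluoride, which is activated by the ortho formyl group, and this should give dialdehyde 26 directly. Steps 16 and 17 follow unchanged.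

2. Step 8. The lithiated dichlorovinyl ether may expel the aryloxide instead of chloride, n-BuLi may attack the aryl chloride or the benzylic positions, or the alkynyl ether may hydrate during work-up. Fallback, setting out from 8 and returning at 15: a copper-catalysed dibromoalkene coupling that needs no organolithium. NaBH4 reduction of 8 gives salicyl alcohol 7, here isolated, and selective silylation of its primary hydroxyl (TBSCl 1 equiv, imidazole, DMF, 0 °C) gives 2-(benzyloxy)-6-{[(tert-butyldimethylsilyl)oxy]methyl}-3-chloro-4-methoxyphenol F2. The coupling partner tert-butyl[(3,3-dibromoprop-2-en-1-yl)oxy]dimethylsilane F3 comes from (tert-butyldimethylsilyloxy)acetaldehyde with CBr4 and PPh3. Coupling of F2 with F3 (CuI, 2,2'-bipyridine, K3PO4, toluene, 110 °C) replaces the less hindered bromine and should give the (Z)-3-(ArO)-3-bromoprop-2-en-1-yl silyl ether F4. Anti elimination of HBr from F4 with KOtBu in THF then gives 15.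

3. Step 11. The volatile, base- and acid-sensitive 3-methylcyclobutenone may be lost on isolation, or the zinc reduction may go on to ring-opened or over-reduced material. Fallback, setting out from 15 and returning at 23: the same vinylketene 19 is generated by photochemical Wolff rearrangement (the second-generation form of the benzannulation). Purchased 3-methylbut-3-en-2-one is trifluoroacetylated on its methyl group (LiN(SiMe3)2, CF3CO2CH2CF3, THF, −78 °C) to 1,1,1-trifluoro-5-methylhex-5-ene-2,4-dione F5. Detrifluoroacetylative diazo transfer (MsN3, Et3N, H2O, MeCN) gives 1-diazo-3-methylbut-3-en-2-one F6. Irradiation of F6 with 15 in CH2Cl2 (medium-pressure Hg lamp, Pyrex filter) should give 19 with loss of nitrogen and then adduct 20, and heating in toluene carries 20 through 21 and 22 to 23.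

**Further compounds**

F1 | step 12 | 2-(benzyloxy)-6-fluoro-4-methylbenzaldehyde | Cc1cc(F)c(C=O)c(OCc2ccccc2)c1
F2 | step 8 | 2-(benzyloxy)-6-{[(tert-butyldimethylsilyl)oxy]methyl}-3-chloro-4-methoxyphenol | COc1cc(CO[Si](C)(C)C(C)(C)C)c(O)c(OCc2ccccc2)c1Cl
F3 | step 8 | tert-butyl[(3,3-dibromoprop-2-en-1-yl)oxy]dimethylsilane | CC(C)(C)[Si](C)(C)OCC=C(Br)Br
F4 | step 8 | tert-butyl({(2Z)-3-bromo-3-[2-(benzyloxy)-6-{[(tert-butyldimethylsilyl)oxy]methyl}-3-chloro-4-methoxyphenoxy]prop-2-en-1-yl}oxy)dimethylsilane | COc1cc(CO[Si](C)(C)C(C)(C)C)c(O/C(Br)=C/CO[Si](C)(C)C(C)(C)C)c(OCc2ccccc2)c1Cl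
F5 | step 11 | 1,1,1-trifluoro-5-methylhex-5-ene-2,4-dione | CC(=C)C(=O)CC(=O)C(F)(F)F
F6 | step 11 | 1-diazo-3-methylbut-3-en-2-one | CC(=C)C(=O)C=[N+]=[N-]
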